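**Analysis of the target**

The target 22 is a (2S)-flavanone: a 7-hydroxychroman-4-one (benzo ring A fused to pyranone ring C, whose atoms are O1, C2, C3, C4, C4a and C8a) carrying at C2 an aryl group, ring B, to which a 2,2-dimethyldihydropyran, ring D, is fused. Rings B and D together form a 3,4,8-trihydroxy-2,2-dimethylchroman-6-yl unit, whose positions carry primed locants below (O1', C2', C3', C4', C8'). There are three stereocentres: C2 (S) in ring C, and the vicinal pair C3' (R) and C4' (S) in ring D, whose hydroxyl groups are trans. C2 is separated from the diol by the whole of ring B, so neither element can relay to the other and each needs its own source of absolute configuration. The sensitive points are: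
- the flavanone C2, which epimerises once the C4 ketone exists, because base or strong acid opens ring C to the 2'-hydroxychalcone (helped by O1' para to C2);
- the benzylic C4' carbinol ortho to O1', which can ionise in acid and lose the trans relationship;
- the electron-rich, oxidisable ring B;
- the benzylic C2–O1 and C4'–O bonds, which are open to hydrogenolysis.

The hard part is therefore C2: a lone benzylic ether stereocentre flanked only by an aryl group and a methylene, to be set compatibly with the diol and kept while the ketone is unveiled. The strategy rests on ring C being a 2-aryl-4-oxygenated benzopyran: O1, C8a, C4a and C4 are the four-atom unit of an ortho-quinone methide at the oxidation level of a salicylaldehyde, and C3 and C2 are the two carbons of a vinylarene. A [4+2] union forms C3–C4 and O1–C2, closes ring C and sets C2; if C4 carries an alkoxy group at that moment, the ketone is only latent and C2 is not yet labile.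

**Retrosynthetic reasoning**

22 back to 20. The four hydroxyl groups are unveiled last. The two phenols are carried as benzyl ethers (21 to 22 by hydrogenolysis) and the diol as a bis-silyl ether (20 to 21 by buffered fluoride). Both removals are non-basic, which matters because from 20 onwards C2 sits beta to a ketone. Benzyl and silyl groups were chosen because both tolerate every earlier step, including the acid of the key step and the quinone oxidant.

20 back to 18. The C4 carbonyl is traced to a C4 methyl ether. C4–H in 18 is benzylic to ring A and activated by both the ortho oxygen O1 and the para oxygen at C7, so a hydride-abstracting quinone in wet solvent should convert C–H/C–OMe into C=O through hemiketal 19. No bond at C2 is made or broken. What is gained is that ring C can be built at an oxidation level at which C2 cannot epimerise.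

18 back to 15 and 12. This is the central cut: C3–C4 and O1–C2 of ring C are severed together. It is made here because it divides the molecule into two fragments of similar size at the only stereocentre that has no neighbouring handle, and it removes that stereocentre and ring C in one operation. The four-atom partner is acetal 15, which ionises to oxocarbenium ion 16 by loss of one alkoxy group. The two-atom partner is vinylchromane 12, whose terminal carbon is nucleophilic because O1' is para to the vinyl group. The forward reaction has to deliver the 2S configuration under control of a chiral counter-anion; in a stepwise path through cation 17 this means the anion must govern the ring closure as well as the first bond.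

12 back to 8. The vinyl group comes from the aldehyde of 11 by methylenation. It is introduced last in this fragment because a styrene would not survive the oxygen-transfer step. The silyl ethers come from diol 10. The trans-diol is cut at the C4'–O bond: hydrolytic opening of cis-epoxide 9 at the benzylic carbon with inversion gives the trans arrangement. Epoxide 9 comes from chromene 8 by manganese–salen oxygen transfer, for which 2,2-dimethylchromenes are among the best substrates. Keeping the formyl group through these steps is deliberate. It lies para to O1' and withdraws the lone pair that would otherwise support a free C4' cation, so the opening stays invertive.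

8 back to 1 and 3. The dimethylpyran ring is cut at O1'–C2' and C4'–C4a'. Aryl propargyl ether 4 rearranges thermally through 5, 6 and 7 to the chromene, with the only free ortho position fixing the regiochemistry. Ether 4 is assembled from 2 and the tertiary propargylic chloride 3. Compound 2 comes from 1 by alkylation of the dianion at the 3-oxygen, which places the benzyl group where C8'–OH will be.

15 back to 13. The acetal is made from salicylaldehyde 14, and 14 from 13 by benzylation of the 4-hydroxyl; the 2-hydroxyl is held back by its hydrogen bond to the formyl group. This branch is two steps, so the effort of the route is concentrated in the chiral fragment 12 and in the union.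

**Alternatives that were turned down**

Alternative 1: The C3'–C4' bond of ring D is cut. In the forward direction a chiral triazolylidene carbene converts the aryl aldehyde of dialdehyde A1 into an acyl anion equivalent, which adds to the tethered neopentyl-type aryloxy aldehyde and gives hydroxy ketone A2 with C3' set.
- For: it is organocatalytic, the chemoselectivity is clear (the hindered aldehyde has no alpha hydrogen and is the poorer acyl anion precursor), and the bromide is a versatile handle.
- Against: the new stereocentre in A2 is the alpha carbon of an alpha-hydroxy aryl ketone and can epimerise through the enediol under the basic conditions that generate the carbene. C4' then needs a separate trans-selective reduction. The aldehyde-to-aldehyde intramolecular variant is less secure than the aldehyde-to-ketone one.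
- Comparison: it solves only ring D, which the chosen route obtains from chromene 8 in two reliable steps, and leaves C2 and ring C to a separate sequence from the bromide. On one point it is stronger: C2 could then be set by established chemistry, for example asymmetric conjugate arylation of a chromone. In its place the chosen strategy offers one convergent step that makes ring C, two bonds and C2 at once, and a shorter route overall.

Alternative 2: The O1–C8a aryl ether bond of ring C is cut. In the forward direction the alkoxide of beta-hydroxy ketone A3, generated with a carbonate or amide base, displaces the ortho fluoride and gives flavanone A4.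
- For: the stereocentre is made earlier, in an aldol step, and no bond to it is formed or broken in the cyclisation. The ring closure is of a known type, so on the risk of the ring-forming step itself this alternative is stronger than the chosen one.
- Against: a beta-alkoxide of an aryl ketone whose carbinol is para-alkoxybenzylic is prone to retro-aldol cleavage and to dehydration to the chalcone, and either pathway costs material or configuration. The benzyloxy group para to the activating carbonyl weakens the activation for fluoride displacement. The asymmetric aldol of a methyl aryl ketone with an electron-rich aryl aldehyde usually needs a stoichiometric chiral reagent. A4 also still contains the chromene, so the diol would be installed late, beside an epimerisable flavanone and on an arene without an acceptor para to O1', where epoxide opening has more cationic character and the trans selectivity is less safe.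
- Comparison: step counts are similar. The chosen strategy sets C2 catalytically and installs the diol early, at the aldehyde stage, where the electronics favour clean inversion.

Alternative 3: The O1'–C2' bond of ring D is cut. In the forward direction a sulfonic acid activates the trisubstituted epoxide of phenol A5 and the ortho phenol attacks the tertiary carbon, giving chromanol A6 with both carbinol centres already in place.
- For: attack at the tertiary carbon is electronically favoured and the ring closure is conventional.
- Against: A5 needs both stereocentres set in an acyclic benzylic allylic system, in practice through a kinetic resolution by Sharpless asymmetric epoxidation, which discards half of the material, or through a longer sequence. Five-membered ring closure at the secondary epoxide carbon competes. The benzylic silyl ether ortho to a free phenol can ionise under the acid.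
- Comparison: like Alternative 1 it addresses only ring D, where the stereochemical reliability is at best equal to the chromene epoxidation route, and it needs more steps; C2 remains unsolved. The chosen strategy offers the direct construction of ring C with C2.

Key step: step 10

Assumption: which antipode of the chiral acid gives the 2S configuration cannot be predicted and is fixed by a screen of both enantiomers. Compound 18 is written as the expected 2,4-cis isomer; its C4 epimer, if formed, is carried into step 11 with it.

**Route**

Step 1
Reactants: 1 3,4-dihydroxybenzaldehyde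
Product: 2 3-(benzyloxy)-4-hydroxybenzaldehyde
Conditions: NaH (2.2 equiv), DMSO, rt; BnCl (1.0 equiv), rt; aq. HCl work-up
Reagents that add atoms: benzyl chloride, ClCc1ccccc1
Why: Williamson etherification of the doubly deprotonated 1: the 4-phenoxide is delocalised into the para formyl group, so the 3-phenoxide is the more nucleophilic oxygen and should take the single equivalent of benzyl chloride. This is the reverse of the monoanion selectivity and a known way to 3-O-alkylated 3,4-dihydroxybenzaldehydes.

Step 2
Reactants: 2 3-(benzyloxy)-4-hydroxybenzaldehyde; 3 3-chloro-3-methylbut-1-yne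
Product: 4 3-(benzyloxy)-4-[(2-methylbut-3-yn-2-yl)oxy]benzaldehyde
Conditions: CuCl2·2H2O (0.5 mol%), DBU (1.3 equiv), MeCN, 0 °C
Reagents that add atoms: none
Why: Copper-catalysed O-alkylation of a phenol by a tertiary propargylic chloride; the only free hydroxyl is the one at C4, and acceptor-substituted phenols are good substrates for this etherification.

Step 3
Reactants: 4 3-(benzyloxy)-4-[(2-methylbut-3-yn-2-yl)oxy]benzaldehyde
Product: 8 8-(benzyloxy)-2,2-dimethyl-2H-chromene-6-carbaldehyde, via allenyl dienone 5 (not isolated), via ortho-allenylphenol 6 (not isolated), via ortho-quinone methide 7 (not isolated)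
Conditions: PhNEt2, 180 °C
Reagents that add atoms: none
Why: Aromatic propargyl Claisen rearrangement to the only free ortho position gives 5, which enolises to 6; a 1,5-hydrogen shift gives 7 and oxa-6π-electrocyclisation closes the 2H-chromene. The gem-dimethyl group accelerates the [3,3] step, and rearrangement to the benzyloxy-bearing ortho carbon cannot rearomatise, so a single regioisomer is expected.

Step 4
Reactants: 8 8-(benzyloxy)-2,2-dimethyl-2H-chromene-6-carbaldehyde
Product: 9 (3R,4R)-8-(benzyloxy)-3,4-epoxy-2,2-dimethylchromane-6-carbaldehyde
Conditions: (R,R)-[N,N'-bis(3,5-di-tert-butylsalicylidene)cyclohexane-1,2-diaminato]MnCl (4 mol%), 4-phenylpyridine N-oxide (20 mol%), aq. NaOCl (Na2HPO4 buffer, pH 11.3), CH2Cl2, 0 °C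
Reagents that add atoms: sodium hypochlorite, [Na+].[O-]Cl
Why: Jacobsen–Katsuki epoxidation with the chloride complex of trivalent manganese; cis-disubstituted, aryl-conjugated 2,2-dimethylchromenes are among its best substrates, and the (R,R)-catalyst should give the (3R,4R)-epoxide, mirroring the (S,S)-catalyst and (3S,4S)-epoxide pairing known for 6-acceptor chromenes. The non-enolisable, donor-substituted aryl aldehyde should survive buffered hypochlorite at 0 °C.

Step 5
Reactants: 9 (3R,4R)-8-(benzyloxy)-3,4-epoxy-2,2-dimethylchromane-6-carbaldehyde
Product: 10 (3R,4S)-8-(benzyloxy)-3,4-dihydroxy-2,2-dimethylchromane-6-carbaldehyde (3,4-trans)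
Conditions: HClO4 (cat.), THF/H2O, 0 °C to rt
Reagents that add atoms: water, O
Why: Acid-catalysed epoxide hydrolysis: water opens the protonated epoxide at the benzylic carbon C4 with inversion while C3 keeps its configuration, so the (3R,4R)-epoxide should give the (3R,4S)-trans-diol. The formyl group para to the ring oxygen withdraws the lone pair that would stabilise a free C4 cation, which keeps the opening invertive.

Step 6
Reactants: 10 (3R,4S)-8-(benzyloxy)-3,4-dihydroxy-2,2-dimethylchromane-6-carbaldehyde
Product: 11 (3R,4S)-8-(benzyloxy)-3,4-bis[(tert-butyldimethylsilyl)oxy]-2,2-dimethylchromane-6-carbaldehyde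
Conditions: TBSOTf (3 equiv), 2,6-lutidine (5 equiv), CH2Cl2, 0 °C to rt
Reagents that add atoms: tert-butyldimethylsilyl trifluoromethanesulfonate, CC(C)(C)[Si](C)(C)OS(=O)(=O)C(F)(F)F
Why: Silylation with the silyl triflate is strong enough to cap the hindered C3 hydroxyl next to the quaternary carbon as well as the benzylic one; the aldehyde has no alpha hydrogen and is inert to these conditions.

Step 7
Reactants: 11 (3R,4S)-8-(benzyloxy)-3,4-bis[(tert-butyldimethylsilyl)oxy]-2,2-dimethylchromane-6-carbaldehyde
Product: 12 (3R,4S)-8-(benzyloxy)-3,4-bis[(tert-butyldimethylsilyl)oxy]-6-ethenyl-2,2-dimethylchromane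
Conditions: Ph3PCH3Br, KOtBu, THF, 0 °C to rt
Reagents that add atoms: methyltriphenylphosphonium bromide, C[P+](c1ccccc1)(c1ccccc1)c1ccccc1.[Br-]
Why: Wittig methylenation of an aryl aldehyde with the unstabilised ylide; silyl and benzyl ethers are stable to the ylide and no stereocentre is near the reacting carbon.

Step 8
Reactants: 13 2,4-dihydroxybenzaldehyde
Product: 14 4-(benzyloxy)-2-hydroxybenzaldehyde
Conditions: BnBr (1.05 equiv), NaHCO3, MeCN, 80 °C
Reagents that add atoms: benzyl bromide, BrCc1ccccc1
Why: Williamson etherification under weak base: the 2-hydroxyl is tied up in a hydrogen bond to the formyl group and is less acidic, so the 4-hydroxyl should be alkylated selectively.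

Step 9
Reactants: 14 4-(benzyloxy)-2-hydroxybenzaldehyde
Product: 15 5-(benzyloxy)-2-(dimethoxymethyl)phenol
Conditions: HC(OMe)3 (3 equiv), MeOH, pyridinium p-toluenesulfonate (cat.), rt; Et3N quench, concentration; used crude at once
Reagents that add atoms: trimethyl orthoformate, COC(OC)OC; methanol, CO
Why: Acid-catalysed acetalisation driven by the orthoformate, which is converted to methyl formate. The ortho-hydroxy acetal is acid-labile, so the acid is neutralised before concentration and the material is not chromatographed on silica.

Step 10
Reactants: 15 5-(benzyloxy)-2-(dimethoxymethyl)phenol; 12 (3R,4S)-8-(benzyloxy)-3,4-bis[(tert-butyldimethylsilyl)oxy]-6-ethenyl-2,2-dimethylchromane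
Product: 18 (2S,4S)-7-(benzyloxy)-2-[(3R,4S)-8-(benzyloxy)-3,4-bis[(tert-butyldimethylsilyl)oxy]-2,2-dimethylchroman-6-yl]-4-methoxychromane, via oxocarbenium ion 16 (not isolated), via benzylic cation 17 (not isolated)
Conditions: chiral confined Brønsted acid (BINOL-derived imidodiphosphorimidate, IDPi, with N-triflyl groups and 3,3'-aryl substituents, 5 mol%), 15 (1.3 equiv), 5 Å molecular sieves, CH2Cl2, −60 to −40 °C; Et3N quench
Reagents that add atoms: none
Why: Proposed new method: the confined acid protonates one methoxy group of 15 and expels methanol, giving oxocarbenium ion 16 (an O-methylated ortho-quinone methide) as a contact ion pair with the chiral anion, to which the free ortho hydroxyl can hydrogen-bond. The terminal alkene carbon of 12 attacks the carbenium carbon (C3–C4 bond), and the positive charge arising at the internal carbon, stabilised by the para oxygen O1' (cation 17 in the stepwise limit), is captured by the phenol oxygen (O1–C2 bond); the closest known reactions are chiral phosphoric acid-catalysed [4+2] additions of ortho-quinone methides to styrenes giving 2-arylchromans and Lewis acid-promoted [4+2] additions of salicylaldehyde acetals to alkenes, but an enantioselective version with a simple acetal and an unfunctionalised vinylarene has not been shown. Ring C is closed as a six-membered ring in an asynchronous inverse-demand hetero-[4+2] mode (O1, C8a, C4a and C4 from 16, C3 and C2 from the alkene), the second bond amounting to a 6-exo-trig capture of the quinoid benzylic cation by oxygen. C2 is controlled by the chiral counter-anion, which has to stay associated through both bond-forming events and shield one face of 17; the stereocentres of ring D are five bonds away, so catalyst control should prevail, and they make the two C2 epimers diastereomers and hence separable. C4 is expected mainly cis to the C2 aryl group (both pseudo-equatorial in a half-chair closure) and is erased in step 11. Regiochemistry follows from the polarisation of the alkene by the para oxygen, and chemoselectivity from the acetal of 15 ionising far more readily than the C4' silyl ether of 12, whose cation is destabilised by the adjacent C3' oxygen. The selectivity the step needs is 2S in both C4 epimers: a stepwise path sets C4 first and would pass any cis/trans leakage on to C2 unless the anion governs the ring closure itself.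

Step 11
Reactants: 18 (2S,4S)-7-(benzyloxy)-2-[(3R,4S)-8-(benzyloxy)-3,4-bis[(tert-butyldimethylsilyl)oxy]-2,2-dimethylchroman-6-yl]-4-methoxychromane
Product: 20 (2S)-7-(benzyloxy)-2-[(3R,4S)-8-(benzyloxy)-3,4-bis[(tert-butyldimethylsilyl)oxy]-2,2-dimethylchroman-6-yl]chroman-4-one, via methyl hemiketal 19 (not isolated)
Conditions: DDQ (1.5 equiv), CH2Cl2/pH 7 phosphate buffer (10:1), 0 °C to rt
Reagents that add atoms: water, O
Why: DDQ oxidation of an electron-rich benzylic ether, the chemistry of oxidative 2,4-dimethoxybenzyl ether cleavage: hydride transfer from C4–H, activated by the ortho oxygen O1 and the para oxygen at C7, then capture by water gives hemiketal 19, which loses methanol to the ketone. C2–H is less activated (its oxygen is an aryl ether oxygen and its arene has one para donor), no bond to C2 is touched, and both C4 epimers converge on 20.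

Step 12
Reactants: 20 (2S)-7-(benzyloxy)-2-[(3R,4S)-8-(benzyloxy)-3,4-bis[(tert-butyldimethylsilyl)oxy]-2,2-dimethylchroman-6-yl]chroman-4-one
Product: 21 (2S)-7-(benzyloxy)-2-[(3R,4S)-8-(benzyloxy)-3,4-dihydroxy-2,2-dimethylchroman-6-yl]chroman-4-one
Conditions: HF·pyridine, pyridine, THF, 0 °C to rt
Reagents that add atoms: none
Why: Desilylation by buffered hydrogen fluoride. Basic fluoride sources are avoided because they would open the flavanone to the 2'-hydroxychalcone by retro-oxa-Michael reaction and cost the C2 configuration.

Step 13
Reactants: 21 (2S)-7-(benzyloxy)-2-[(3R,4S)-8-(benzyloxy)-3,4-dihydroxy-2,2-dimethylchroman-6-yl]chroman-4-one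
Product: 22 (2S)-7-hydroxy-2-[(3R,4S)-3,4,8-trihydroxy-2,2-dimethylchroman-6-yl]chroman-4-one
Conditions: H2 (1 atm), Pd/C (10 wt%), EtOAc, rt
Reagents that add atoms: none
Why: Hydrogenolysis of the two aryl benzyl ethers, which under neutral conditions should be much faster than cleavage of the benzylic C4' hydroxyl or the C2–O1 bond or reduction of the ortho-oxygenated aryl ketone. The polar product is isolated by filtration and evaporation without aqueous work-up.

**Compound list**

1 | 3,4-dihydroxybenzaldehyde | O=Cc1ccc(O)c(O)c1 | starting material
2 | 3-(benzyloxy)-4-hydroxybenzaldehyde | O=Cc1ccc(O)c(OCc2ccccc2)c1 | intermediate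
3 | 3-chloro-3-methylbut-1-yne | CC(C)(Cl)C#C | starting material
4 | 3-(benzyloxy)-4-[(2-methylbut-3-yn-2-yl)oxy]benzaldehyde | O=Cc1ccc(OC(C)(C)C#C)c(OCc2ccccc2)c1 | intermediate
5 | 5-(benzyloxy)-3-(3-methylbuta-1,2-dien-1-yl)-4-oxocyclohexa-1,5-diene-1-carbaldehyde (allenyl dienone, formed in the flask in step 3) | O=CC1=CC(C=C=C(C)C)C(=O)C(OCc2ccccc2)=C1 | intermediate
6 | 3-(benzyloxy)-4-hydroxy-5-(3-methylbuta-1,2-dien-1-yl)benzaldehyde (formed in the flask in step 3) | O=Cc1cc(OCc2ccccc2)c(O)c(C=C=C(C)C)c1 | intermediate
7 | 5-(benzyloxy)-3-(3-methylbut-2-en-1-ylidene)-4-oxocyclohexa-1,5-diene-1-carbaldehyde (ortho-quinone methide, formed in the flask in step 3) | O=CC1=CC(=CC=C(C)C)C(=O)C(OCc2ccccc2)=C1 | intermediate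
8 | 8-(benzyloxy)-2,2-dimethyl-2H-chromene-6-carbaldehyde | CC1(C)C=Cc2cc(C=O)cc(OCc3ccccc3)c2O1 | intermediate
9 | (3R,4R)-8-(benzyloxy)-3,4-epoxy-2,2-dimethylchromane-6-carbaldehyde | CC1(C)Oc2c(OCc3ccccc3)cc(C=O)cc2[C@H]4O[C@@H]14 | intermediate
10 | (3R,4S)-8-(benzyloxy)-3,4-dihydroxy-2,2-dimethylchromane-6-carbaldehyde | CC1(C)Oc2c(OCc3ccccc3)cc(C=O)cc2[C@H](O)[C@H]1O | intermediate
11 | (3R,4S)-8-(benzyloxy)-3,4-bis[(tert-butyldimethylsilyl)oxy]-2,2-dimethylchromane-6-carbaldehyde | CC1(C)Oc2c(OCc3ccccc3)cc(C=O)cc2[C@H](O[Si](C)(C)C(C)(C)C)[C@H]1O[Si](C)(C)C(C)(C)C | intermediate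
12 | (3R,4S)-8-(benzyloxy)-3,4-bis[(tert-butyldimethylsilyl)oxy]-6-ethenyl-2,2-dimethylchromane | CC1(C)Oc2c(OCc3ccccc3)cc(C=C)cc2[C@H](O[Si](C)(C)C(C)(C)C)[C@H]1O[Si](C)(C)C(C)(C)C | intermediate
13 | 2,4-dihydroxybenzaldehyde | O=Cc1ccc(O)cc1O | starting material
14 | 4-(benzyloxy)-2-hydroxybenzaldehyde | O=Cc1ccc(OCc2ccccc2)cc1O | intermediate
15 | 5-(benzyloxy)-2-(dimethoxymethyl)phenol | COC(OC)c1ccc(OCc2ccccc2)cc1O | intermediate
16 | [4-(benzyloxy)-2-hydroxybenzylidene](methyl)oxonium, paired with the chiral anion (formed in the flask in step 10) | C[O+]=Cc1ccc(OCc2ccccc2)cc1O | intermediate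
17 | (3S)-1-[(3R,4S)-8-(benzyloxy)-3,4-bis[(tert-butyldimethylsilyl)oxy]-2,2-dimethylchroman-6-yl]-3-[4-(benzyloxy)-2-hydroxyphenyl]-3-methoxypropan-1-ylium (formed in the flask in step 10) | CC1(C)Oc2c(OCc3ccccc3)cc([CH+]C[C@H](OC)c4ccc(OCc5ccccc5)cc4O)cc2[C@H](O[Si](C)(C)C(C)(C)C)[C@H]1O[Si](C)(C)C(C)(C)C | intermediate
18 | (2S,4S)-7-(benzyloxy)-2-[(3R,4S)-8-(benzyloxy)-3,4-bis[(tert-butyldimethylsilyl)oxy]-2,2-dimethylchroman-6-yl]-4-methoxychromane (2,4-cis) | CC1(C)Oc2c(OCc3ccccc3)cc([C@@H]4C[C@H](OC)c5ccc(OCc6ccccc6)cc5O4)cc2[C@H](O[Si](C)(C)C(C)(C)C)[C@H]1O[Si](C)(C)C(C)(C)C | intermediate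
19 | (2S)-7-(benzyloxy)-2-[(3R,4S)-8-(benzyloxy)-3,4-bis[(tert-butyldimethylsilyl)oxy]-2,2-dimethylchroman-6-yl]-4-methoxychroman-4-ol (formed in the flask in step 11) | CC1(C)Oc2c(OCc3ccccc3)cc([C@@H]4CC(O)(OC)c5ccc(OCc6ccccc6)cc5O4)cc2[C@H](O[Si](C)(C)C(C)(C)C)[C@H]1O[Si](C)(C)C(C)(C)C | intermediate
20 | (2S)-7-(benzyloxy)-2-[(3R,4S)-8-(benzyloxy)-3,4-bis[(tert-butyldimethylsilyl)oxy]-2,2-dimethylchroman-6-yl]chroman-4-one | CC1(C)Oc2c(OCc3ccccc3)cc([C@@H]4CC(=O)c5ccc(OCc6ccccc6)cc5O4)cc2[C@H](O[Si](C)(C)C(C)(C)C)[C@H]1O[Si](C)(C)C(C)(C)C | intermediate
21 | (2S)-7-(benzyloxy)-2-[(3R,4S)-8-(benzyloxy)-3,4-dihydroxy-2,2-dimethylchroman-6-yl]chroman-4-one | CC1(C)Oc2c(OCc3ccccc3)cc([C@@H]4CC(=O)c5ccc(OCc6ccccc6)cc5O4)cc2[C@H](O)[C@H]1O | intermediate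
22 | (2S)-7-hydroxy-2-[(3R,4S)-3,4,8-trihydroxy-2,2-dimethylchroman-6-yl]chroman-4-one | CC1(C)Oc2c(O)cc([C@@H]3CC(=O)c4ccc(O)cc4O3)cc2[C@H](O)[C@H]1O | target

**Step count and risk**

Total: 13 steps. Longest linear sequence: 11 steps (steps 1 to 7, then 10 to 13); the second branch (steps 8 and 9) joins at step 10.

Least certain steps:

Step 10 (key step). Several things may go wrong:
- Poor facial selectivity at C2. Cation 17 is well stabilised and may live long enough to leave the chiral pocket before oxygen closes the ring, and any cis/trans leakage in a stepwise path then appears as loss of C2 purity.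
- Epimerisation of the product. The para-alkoxybenzylic C2–O1 bond can re-ionise under the strong acid.
- Cationic oligomerisation of the electron-rich vinylarene, or self-condensation of the acetal.

The fallback uses known chemistry, sets out from aldehyde 11 and returns at flavanone 20. Claisen–Schmidt condensation of 11 with commercial 1-[4-(benzyloxy)-2-hydroxyphenyl]ethan-1-one (CC(=O)c1ccc(OCc2ccccc2)cc1O; KOH, EtOH, rt) should give the 2'-hydroxychalcone (E)-1-[4-(benzyloxy)-2-hydroxyphenyl]-3-[(3R,4S)-8-(benzyloxy)-3,4-bis[(tert-butyldimethylsilyl)oxy]-2,2-dimethylchroman-6-yl]prop-2-en-1-one F1. Its oxa-Michael cyclisation (NaOAc, EtOH, reflux) closes ring C without facial control. Because ring D is already enantiopure, the two C2 epimers are diastereomers. Compound 20 is separated by chromatography from (2R)-7-(benzyloxy)-2-[(3R,4S)-8-(benzyloxy)-3,4-bis[(tert-butyldimethylsilyl)oxy]-2,2-dimethylchroman-6-yl]chroman-4-one F2, which is returned to the chalcone/flavanone equilibrium under the same conditions and recycled. The catalytic setting of C2 is given up, and steps 7 to 9 fall away.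

Step 11. Hydride abstraction may occur at the wrong site: C2–H is also a para-alkoxybenzylic ether hydrogen, and oxidation there would destroy the stereocentre. Over-oxidation of ring C is a second possibility. The fallback sets out from 18 and returns at 20. The doubly activated benzylic methoxy group is exchanged for hydroxyl in THF/H2O with a trace of pyridinium p-toluenesulfonate, giving (2S)-7-(benzyloxy)-2-[(3R,4S)-8-(benzyloxy)-3,4-bis[(tert-butyldimethylsilyl)oxy]-2,2-dimethylchroman-6-yl]chroman-4-ol F3 as a mixture of C4 epimers. This alcohol is oxidised with Dess–Martin periodinane buffered with NaHCO3, an oxidant that does not act by hydride abstraction from ether C–H bonds.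

Step 9. The acetal may revert to the aldehyde, or ionise and self-condense, during isolation, because the ortho hydroxyl and the para benzyloxy group both assist loss of methoxide. The fallback sets out from 14 and returns at 18. The acetal is not isolated: 14, trimethyl orthoformate and 12 are combined with the acid of step 10, so that 15 forms and is consumed in the same flask, in the manner of Lewis acid-promoted three-component chroman syntheses from salicylaldehydes, orthoformates and alkenes. This fallback makes no new compound (F0).

Step 13. Reduction may go too far: hydrogenolysis of the benzylic C4' hydroxyl or of the C2–O1 bond (opening ring C to a dihydrochalcone), or reduction of the ketone. The fallback sets out from 20 and returns at 22 by exchanging the order of the two deprotections. Hydrogenolysis of 20 (H2, Pd/C, EtOAc) while the C4' oxygen is still silylated, and so shielded from the catalyst surface, should give (2S)-2-[(3R,4S)-3,4-bis[(tert-butyldimethylsilyl)oxy]-8-hydroxy-2,2-dimethylchroman-6-yl]-7-hydroxychroman-4-one F4. HF·pyridine then frees the diol.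

Step 1. Alkylation may be unselective (4-O- or bis-benzylation) if dianion formation is incomplete, since the monoanion reacts at the 4-oxygen. The fallback sets out from 1 and returns at 4, and uses the monoanion selectivity instead. With one equivalent of DBU only the more acidic 4-hydroxyl is ionised, so CuCl2-catalysed propargylation with 3 should give 3-hydroxy-4-[(2-methylbut-3-yn-2-yl)oxy]benzaldehyde F5. Ordinary benzylation of the remaining phenol (BnBr, K2CO3, DMF) then gives 4.

**Further compounds**

F1 | step 10 | (E)-1-[4-(benzyloxy)-2-hydroxyphenyl]-3-[(3R,4S)-8-(benzyloxy)-3,4-bis[(tert-butyldimethylsilyl)oxy]-2,2-dimethylchroman-6-yl]prop-2-en-1-one | CC1(C)Oc2c(OCc3ccccc3)cc(/C=C/C(=O)c4ccc(OCc5ccccc5)cc4O)cc2[C@H](O[Si](C)(C)C(C)(C)C)[C@H]1O[Si](C)(C)C(C)(C)C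
F2 | step 10 | (2R)-7-(benzyloxy)-2-[(3R,4S)-8-(benzyloxy)-3,4-bis[(tert-butyldimethylsilyl)oxy]-2,2-dimethylchroman-6-yl]chroman-4-one | CC1(C)Oc2c(OCc3ccccc3)cc([C@H]4CC(=O)c5ccc(OCc6ccccc6)cc5O4)cc2[C@H](O[Si](C)(C)C(C)(C)C)[C@H]1O[Si](C)(C)C(C)(C)C
F0 | step 9 | none | none
F3 | step 11 | (2S)-7-(benzyloxy)-2-[(3R,4S)-8-(benzyloxy)-3,4-bis[(tert-butyldimethylsilyl)oxy]-2,2-dimethylchroman-6-yl]chroman-4-ol | CC1(C)Oc2c(OCc3ccccc3)cc([C@@H]4CC(O)c5ccc(OCc6ccccc6)cc5O4)cc2[C@H](O[Si](C)(C)C(C)(C)C)[C@H]1O[Si](C)(C)C(C)(C)C
F4 | step 13 | (2S)-2-[(3R,4S)-3,4-bis[(tert-butyldimethylsilyl)oxy]-8-hydroxy-2,2-dimethylchroman-6-yl]-7-hydroxychroman-4-one | CC1(C)Oc2c(O)cc([C@@H]3CC(=O)c4ccc(O)cc4O3)cc2[C@H](O[Si](C)(C)C(C)(C)C)[C@H]1O[Si](C)(C)C(C)(C)C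
F5 | step 1 | 3-hydroxy-4-[(2-methylbut-3-yn-2-yl)oxy]benzaldehyde | O=Cc1ccc(OC(C)(C)C#C)c(O)c1
A1 | alternative 1 | 3-(benzyloxy)-5-bromo-2-[(2-methyl-1-oxopropan-2-yl)oxy]benzaldehyde | O=Cc1cc(Br)cc(OCc2ccccc2)c1OC(C)(C)C=O
A2 | alternative 1 | (3S)-8-(benzyloxy)-6-bromo-3-hydroxy-2,2-dimethylchroman-4-one | CC1(C)Oc2c(OCc3ccccc3)cc(Br)cc2C(=O)[C@H]1O
A3 | alternative 2 | (3S)-1-[4-(benzyloxy)-2-fluorophenyl]-3-[8-(benzyloxy)-2,2-dimethyl-2H-chromen-6-yl]-3-hydroxypropan-1-one | CC1(C)C=Cc2cc([C@@H](O)CC(=O)c3ccc(OCc4ccccc4)cc3F)cc(OCc3ccccc3)c2O1
A4 | alternative 2 | (2S)-7-(benzyloxy)-2-[8-(benzyloxy)-2,2-dimethyl-2H-chromen-6-yl]chroman-4-one | CC1(C)C=Cc2cc([C@@H]3CC(=O)c4ccc(OCc5ccccc5)cc4O3)cc(OCc3ccccc3)c2O1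
A5 | alternative 3 | 2-(benzyloxy)-4-bromo-6-{(S)-[(tert-butyldimethylsilyl)oxy][(2R)-3,3-dimethyloxiran-2-yl]methyl}phenol | Oc1c(OCc2ccccc2)cc(Br)cc1[C@H](O[Si](C)(C)C(C)(C)C)[C@H]3OC3(C)C
A6 | alternative 3 | (3R,4S)-8-(benzyloxy)-6-bromo-4-[(tert-butyldimethylsilyl)oxy]-2,2-dimethylchroman-3-ol | CC1(C)Oc2c(OCc3ccccc3)cc(Br)cc2[C@H](O[Si](C)(C)C(C)(C)C)[C@H]1O
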